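**Strategy**

The cyclohexene (C1 bearing the keto-enol chain, C2 the guaiacyl group, C3H2, C4=C5, C6 the veratryl group) is cut at C1–C6, the bond between a carbonyl α-carbon and an allylic, benzylic carbon flanking C4=C5, which is the trace of an ester-enolate Claisen shift. Heating the silyl ketene acetal of a trans-4-aryl-6-[(E)-styryl] δ-lactone forms C1–C6, opens the lactone, moves the alkene into the new carbocycle and sets C6 cis to C2 through a tether-enforced boat. The precursor is the (4S,6R)-lactone whose 4-aryl group is a triisopropylsilyl-protected guaiacyl group. C1 is corrected afterwards by equilibration of a methyl ketone, whose methyl group is extended by aldol addition and oxidation.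

Key step: step 6

**Remarks on the chemistry**

- Cyclohexene locants are fixed as C1 (acyl CH), C2 (guaiacyl CH), C3 (CH2), C4=C5, C6 (veratryl CH); names and descriptors use these locants (target: 1R,2S,6R). Lactone atoms are called "position 4" and "position 6". Guaiacyl = 4-hydroxy-3-methoxyphenyl; veratryl = 3,4-dimethoxyphenyl; Ar = 3-methoxy-4-(triisopropylsilyloxy)phenyl.
- The 1,3-diketone of 20 and 21 is written as the enol tautomer of the target structure; keto and enol forms are one compound.
- The ring phenol is carried as a triisopropylsilyl ether, because a more labile silyl ether would not be expected to survive the aqueous base, methyllithium and methoxide steps.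
- C1 is equilibrated as the acetyl compound, and the side chain is then built from the unhindered methyl group.
- (+)-Ipc2B(allyl) is assumed to be used as the commercial pentane solution; the configuration and enantiomeric purity of 3 would be checked (Mosher esters) before continuing.

**Route**

Step 1
Reactants: 1 (E)-3,4-dimethoxycinnamaldehyde
Product: 3 (R,E)-1-(3,4-dimethoxyphenyl)hexa-1,5-dien-3-ol, via borinate 2 (not isolated)
Conditions: (+)-Ipc2B(allyl) (1 M in pentane, 1.2 equiv), Et2O, −78 °C; then 3 M NaOH, 30% H2O2, 0 °C → rt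
Reagents that add atoms: (+)-B-allyldiisopinocampheylborane, C=CCB([C@H]1C[C@H]2C[C@@H]([C@@H]1C)C2(C)C)[C@H]1C[C@H]2C[C@@H]([C@@H]1C)C2(C)C
Why: Brown allylboration through a closed six-membered chair transition state, in which the isopinocampheyl groups of the (+)-reagent should direct the allyl group to the Re face of the aldehyde carbonyl (1,2-addition) and so set the R carbinol centre.

Step 2
Reactants: 3 (R,E)-1-(3,4-dimethoxyphenyl)hexa-1,5-dien-3-ol; 4 acryloyl chloride
Product: 5 (R,E)-1-(3,4-dimethoxyphenyl)hexa-1,5-dien-3-yl acrylate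
Conditions: Et3N (2 equiv), 4-(dimethylamino)pyridine (5 mol%), CH2Cl2, 0 °C
Reagents that add atoms: none
Why: O-acylation of the secondary alcohol by the acid chloride (nucleophilic acyl substitution under amine base), which does not touch the carbinol centre.

Step 3
Reactants: 5 (R,E)-1-(3,4-dimethoxyphenyl)hexa-1,5-dien-3-yl acrylate
Product: 6 (R)-6-[(E)-2-(3,4-dimethoxyphenyl)ethenyl]-5,6-dihydro-2H-pyran-2-one
Conditions: RuCl2(PCy3)2(=CHPh) (first-generation Grubbs catalyst, 8 mol%), CH2Cl2 (5 mM), 40 °C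
Reagents that add atoms: none
Why: Ring-closing olefin metathesis joins the terminal vinyl group and the acrylate with loss of ethylene to close the six-membered unsaturated lactone, while the internal aryl-conjugated alkene should stay out of the cycle with this less reactive catalyst.

Step 4
Reactants: 7 2-methoxy-4-(4,4,5,5-tetramethyl-1,3,2-dioxaborolan-2-yl)phenol
Product: 8 2-[3-methoxy-4-(triisopropylsilyloxy)phenyl]-4,4,5,5-tetramethyl-1,3,2-dioxaborolane
Conditions: TIPSCl (1.2 equiv), imidazole (2.5 equiv), DMF, rt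
Reagents that add atoms: chlorotriisopropylsilane, CC(C)[Si](Cl)(C(C)C)C(C)C
Why: Silylation of the phenol (substitution at silicon with imidazole as base) gives an aryl silyl ether that should resist the aqueous base, amide base, methyllithium and methoxide used later.

Step 5
Reactants: 6 (R)-6-[(E)-2-(3,4-dimethoxyphenyl)ethenyl]-5,6-dihydro-2H-pyran-2-one; 8 silylated arylboronate (1.5 equiv)
Product: 9 (4S,6R)-6-[(E)-2-(3,4-dimethoxyphenyl)ethenyl]-4-Ar-tetrahydro-2H-pyran-2-one (trans lactone)
Conditions: [Rh(cod)OH]2 (3 mol%), K3PO4 (1 equiv), 1,4-dioxane/H2O (10:1), 50 °C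
Reagents that add atoms: none
Why: Rhodium-catalysed 1,4-addition of the arylboronate (Hayashi–Miyaura reaction), in which the aryl–rhodium species should add to position 4 of the half-chair enoate on the face opposite the pseudo-equatorial styryl group at position 6, so that substrate control sets position 4 as S and trans to position 6.

Step 6
Reactants: 9 (4S,6R)-trans lactone
Product: 13 (1S,2S,6R)-6-(3,4-dimethoxyphenyl)-2-Ar-cyclohex-4-ene-1-carboxylic acid (all-cis), via lithium enolate 10 (not isolated), via silyl ketene acetal 11 (not isolated), via silyl ester 12 (not isolated)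
Conditions: TBSCl (1.4 equiv), DMPU, THF, −78 °C; LiN(iPr)2 (1.2 equiv), −78 °C → rt; solvent exchange to PhMe, 105 °C; then 1 M HCl, THF, rt
Reagents that add atoms: none
Why: Deprotonation at the lactone α-carbon and O-silylation give the endocyclic silyl ketene acetal 11, in whose reactive half-chair the styryl group is pseudo-axial and the aryl group pseudo-equatorial (possible without strain only for the trans lactone), so that on heating a concerted suprafacial [3,3] shift forms C1–C6 as the carbinol C–O bond breaks, and dilute acid then hydrolyses the silyl ester 12. The closest known reaction type is the Ireland–Claisen ring contraction of lactone silyl ketene acetals that carry an alkenyl group on the carbinol carbon. The cyclohexene closes by bonding of the ketene acetal carbon to the distal styryl carbon across the lactone, the former carbinol carbon and the two styryl carbons becoming C4, C5 and C6 with C4=C5 endocyclic and cis, and the two-atom tether C2–C3 between the reacting termini permits only a boat-like six-centre transition state. C6 is set by transfer of the carbinol configuration through this boat together with the E geometry of the styryl group, which turns the veratryl group outward and therefore cis to the C2 aryl group, and C1 is fixed in the same transition state because the new bond forms on the ketene acetal face that carried the styryl group while the aryl group of the trans lactone lies on the other face, which leaves the carboxyl group cis to both aryl groups. The selectivity needed is the sense of chirality transfer (C6 relative to C2) and a [3,3] shift in preference to heterolysis of the electron-rich cinnamylic C–O bond; the first is secured by the enforced boat and the trans ring substitution, the second by base-mediated silylation without Lewis acid and a non-polar medium.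

Step 7
Reactants: 13 all-cis acid
Product: 14 1-[(1S,2S,6R)-6-(3,4-dimethoxyphenyl)-2-Ar-cyclohex-4-en-1-yl]ethan-1-one (all-cis methyl ketone)
Conditions: MeLi (4 equiv), Et2O/THF, 0 °C → rt; inverse quench into cold 1 M HCl
Reagents that add atoms: methyllithium, [Li]C
Why: Addition of MeLi to the lithium carboxylate gives a geminal dilithium alkoxide that is stable until the quench and then collapses to the methyl ketone (classical carboxylic acid to methyl ketone conversion), with no ring stereocentre involved in the bond formation.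

Step 8
Reactants: 14 all-cis methyl ketone
Product: 15 1-[(1R,2S,6R)-6-(3,4-dimethoxyphenyl)-2-Ar-cyclohex-4-en-1-yl]ethan-1-one (trans,trans methyl ketone)
Conditions: NaOMe (0.3 equiv), MeOH/THF (2:1), rt
Reagents that add atoms: none
Why: Base-mediated epimerisation by reversible enolisation at C1 (thermodynamic control) should move the acetyl group from its axial position between the two aryl groups to the equatorial position, giving the all-equatorial 1R isomer, while C2 and C6 carry no acidic hydrogen and stay fixed.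

Step 9
Reactants: 16 (E)-3-(4-hydroxy-3-methoxyphenyl)prop-2-enal (coniferaldehyde)
Product: 17 (E)-3-[3-methoxy-4-(triisopropylsilyloxy)phenyl]prop-2-enal
Conditions: TIPSCl (1.2 equiv), imidazole (2.5 equiv), DMF, rt
Reagents that add atoms: chlorotriisopropylsilane, CC(C)[Si](Cl)(C(C)C)C(C)C
Why: Silylation of the phenol as in step 4 (substitution at silicon), which masks the acidic OH before the enolate step and leaves the non-enolisable enal untouched.

Step 10
Reactants: 15 trans,trans methyl ketone; 17 silylated coniferaldehyde (1.2 equiv)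
Product: 19 (E)-1-[(1R,2S,6R)-6-(3,4-dimethoxyphenyl)-2-Ar-cyclohex-4-en-1-yl]-3-hydroxy-5-Ar-pent-4-en-1-one (both carbinol epimers), via lithium enolate 18 (not isolated)
Conditions: LiN(iPr)2 (1.1 equiv), THF, −78 °C; then 17, −78 °C; AcOH quench at −78 °C
Reagents that add atoms: none
Why: Kinetic deprotonation of the methyl group (the hindered C1–H is not removed under these conditions) followed by aldol addition of the lithium enolate to the carbonyl group of the non-enolisable enal; the new carbinol centre forms without control and is removed in step 11.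

Step 11
Reactants: 19 aldol adduct
Product: 20 (2Z,4E)-1-[(1R,2S,6R)-6-(3,4-dimethoxyphenyl)-2-Ar-cyclohex-4-en-1-yl]-3-hydroxy-5-Ar-penta-2,4-dien-1-one (bis-silyl ether of the target)
Conditions: Dess–Martin periodinane (1.2 equiv), CH2Cl2, 0 °C → rt
Reagents that add atoms: none
Why: Dess–Martin oxidation of the allylic β-hydroxy ketone gives the 1,3-diketone, which should rest as the conjugated, hydrogen-bonded enol, and the non-basic conditions leave C1 untouched.

Step 12
Reactants: 20 bis-silyl ether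
Product: 21 (2Z,4E)-1-[(1R,2S,6R)-6-(3,4-dimethoxyphenyl)-2-(4-hydroxy-3-methoxyphenyl)cyclohex-4-en-1-yl]-3-hydroxy-5-(4-hydroxy-3-methoxyphenyl)penta-2,4-dien-1-one (target)
Conditions: Bu4NF (3 equiv), AcOH (3 equiv), THF, 0 °C → rt
Reagents that add atoms: none
Why: Fluoride-mediated cleavage of both aryl silyl ethers (desilylation), buffered with acetic acid so that the base-sensitive enolised diketone and the C1 centre are not exposed to unbuffered fluoride.

**Compound list**

1 | (E)-3-(3,4-dimethoxyphenyl)prop-2-enal | COc1ccc(/C=C/C=O)cc1OC | starting material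
2 | (R,E)-1-(3,4-dimethoxyphenyl)hexa-1,5-dien-3-yl diisopinocampheylborinate (isopinocampheyl groups as in the (+)-reagent) | C=CC[C@H](/C=C/c1ccc(OC)c(OC)c1)OB([C@H]1C[C@H]2C[C@@H]([C@@H]1C)C2(C)C)[C@H]1C[C@H]2C[C@@H]([C@@H]1C)C2(C)C | intermediate
3 | (R,E)-1-(3,4-dimethoxyphenyl)hexa-1,5-dien-3-ol | C=CC[C@H](/C=C/c1ccc(OC)c(OC)c1)O | intermediate
4 | acryloyl chloride | C=CC(=O)Cl | starting material
5 | (R,E)-1-(3,4-dimethoxyphenyl)hexa-1,5-dien-3-yl acrylate | C=CC[C@H](/C=C/c1ccc(OC)c(OC)c1)OC(=O)C=C | intermediate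
6 | (R)-6-[(E)-2-(3,4-dimethoxyphenyl)ethenyl]-5,6-dihydro-2H-pyran-2-one | O=C1C=CC[C@H](/C=C/c2ccc(OC)c(OC)c2)O1 | intermediate
7 | 2-methoxy-4-(4,4,5,5-tetramethyl-1,3,2-dioxaborolan-2-yl)phenol | COc1cc(B2OC(C)(C)C(C)(C)O2)ccc1O | starting material
8 | 2-[3-methoxy-4-(triisopropylsilyloxy)phenyl]-4,4,5,5-tetramethyl-1,3,2-dioxaborolane | COc1cc(B2OC(C)(C)C(C)(C)O2)ccc1O[Si](C(C)C)(C(C)C)C(C)C | intermediate
9 | (4S,6R)-6-[(E)-2-(3,4-dimethoxyphenyl)ethenyl]-4-[3-methoxy-4-(triisopropylsilyloxy)phenyl]tetrahydro-2H-pyran-2-one | O=C1C[C@@H](c2ccc(O[Si](C(C)C)(C(C)C)C(C)C)c(OC)c2)C[C@H](/C=C/c2ccc(OC)c(OC)c2)O1 | intermediate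
10 | lithium (4S,6R)-6-[(E)-2-(3,4-dimethoxyphenyl)ethenyl]-4-[3-methoxy-4-(triisopropylsilyloxy)phenyl]-5,6-dihydro-4H-pyran-2-olate | [Li+].[O-]C1=C[C@@H](c2ccc(O[Si](C(C)C)(C(C)C)C(C)C)c(OC)c2)C[C@H](/C=C/c2ccc(OC)c(OC)c2)O1 | intermediate
11 | tert-butyl({(4S,6R)-6-[(E)-2-(3,4-dimethoxyphenyl)ethenyl]-4-[3-methoxy-4-(triisopropylsilyloxy)phenyl]-5,6-dihydro-4H-pyran-2-yl}oxy)dimethylsilane | CC(C)(C)[Si](C)(C)OC1=C[C@@H](c2ccc(O[Si](C(C)C)(C(C)C)C(C)C)c(OC)c2)C[C@H](/C=C/c2ccc(OC)c(OC)c2)O1 | intermediate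
12 | tert-butyldimethylsilyl (1S,2S,6R)-6-(3,4-dimethoxyphenyl)-2-[3-methoxy-4-(triisopropylsilyloxy)phenyl]cyclohex-4-ene-1-carboxylate | CC(C)(C)[Si](C)(C)OC(=O)[C@H]1[C@@H](c2ccc(O[Si](C(C)C)(C(C)C)C(C)C)c(OC)c2)CC=C[C@H]1c1ccc(OC)c(OC)c1 | intermediate
13 | (1S,2S,6R)-6-(3,4-dimethoxyphenyl)-2-[3-methoxy-4-(triisopropylsilyloxy)phenyl]cyclohex-4-ene-1-carboxylic acid | OC(=O)[C@H]1[C@@H](c2ccc(O[Si](C(C)C)(C(C)C)C(C)C)c(OC)c2)CC=C[C@H]1c1ccc(OC)c(OC)c1 | intermediate
14 | 1-{(1S,2S,6R)-6-(3,4-dimethoxyphenyl)-2-[3-methoxy-4-(triisopropylsilyloxy)phenyl]cyclohex-4-en-1-yl}ethan-1-one | CC(=O)[C@H]1[C@@H](c2ccc(O[Si](C(C)C)(C(C)C)C(C)C)c(OC)c2)CC=C[C@H]1c1ccc(OC)c(OC)c1 | intermediate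
15 | 1-{(1R,2S,6R)-6-(3,4-dimethoxyphenyl)-2-[3-methoxy-4-(triisopropylsilyloxy)phenyl]cyclohex-4-en-1-yl}ethan-1-one | CC(=O)[C@@H]1[C@@H](c2ccc(O[Si](C(C)C)(C(C)C)C(C)C)c(OC)c2)CC=C[C@H]1c1ccc(OC)c(OC)c1 | intermediate
16 | (E)-3-(4-hydroxy-3-methoxyphenyl)prop-2-enal | COc1cc(/C=C/C=O)ccc1O | starting material
17 | (E)-3-[3-methoxy-4-(triisopropylsilyloxy)phenyl]prop-2-enal | COc1cc(/C=C/C=O)ccc1O[Si](C(C)C)(C(C)C)C(C)C | intermediate
18 | lithium 1-{(1R,2S,6R)-6-(3,4-dimethoxyphenyl)-2-[3-methoxy-4-(triisopropylsilyloxy)phenyl]cyclohex-4-en-1-yl}ethen-1-olate | [Li+].[O-]C(=C)[C@@H]1[C@@H](c2ccc(O[Si](C(C)C)(C(C)C)C(C)C)c(OC)c2)CC=C[C@H]1c1ccc(OC)c(OC)c1 | intermediate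
19 | (E)-1-{(1R,2S,6R)-6-(3,4-dimethoxyphenyl)-2-[3-methoxy-4-(triisopropylsilyloxy)phenyl]cyclohex-4-en-1-yl}-3-hydroxy-5-[3-methoxy-4-(triisopropylsilyloxy)phenyl]pent-4-en-1-one (both epimers at the carbinol carbon) | COc1cc(/C=C/C(O)CC(=O)[C@@H]2[C@@H](c3ccc(O[Si](C(C)C)(C(C)C)C(C)C)c(OC)c3)CC=C[C@H]2c2ccc(OC)c(OC)c2)ccc1O[Si](C(C)C)(C(C)C)C(C)C | intermediate
20 | (2Z,4E)-1-{(1R,2S,6R)-6-(3,4-dimethoxyphenyl)-2-[3-methoxy-4-(triisopropylsilyloxy)phenyl]cyclohex-4-en-1-yl}-3-hydroxy-5-[3-methoxy-4-(triisopropylsilyloxy)phenyl]penta-2,4-dien-1-one | COc1cc(/C=C/C(O)=C/C(=O)[C@@H]2[C@@H](c3ccc(O[Si](C(C)C)(C(C)C)C(C)C)c(OC)c3)CC=C[C@H]2c2ccc(OC)c(OC)c2)ccc1O[Si](C(C)C)(C(C)C)C(C)C | intermediate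
21 | (2Z,4E)-1-[(1R,2S,6R)-6-(3,4-dimethoxyphenyl)-2-(4-hydroxy-3-methoxyphenyl)cyclohex-4-en-1-yl]-3-hydroxy-5-(4-hydroxy-3-methoxyphenyl)penta-2,4-dien-1-one | COc1cc(/C=C/C(O)=C/C(=O)[C@@H]2[C@@H](c3ccc(O)c(OC)c3)CC=C[C@H]2c2ccc(OC)c(OC)c2)ccc1O | target

**Step count and risk**

Total step count: 12. Longest linear sequence: 10 steps (1, 2, 3, 5, 6, 7, 8, 10, 11, 12).

Steps most likely to fail:

1. Step 6. The ketene acetal may undergo heterolysis of its electron-rich cinnamylic C–O bond (loss of chirality transfer, elimination to a dienoic acid), or decay thermally before the strained boat is reached. The fallback makes the same C1–C6 bond by an acyclic ester-enolate Claisen rearrangement through a chair and closes the ring by metathesis; it sets out from 8 and returns at 15. Addition of 8 to commercial 5,6-dihydro-2H-pyran-2-one under Rh(acac)(C2H4)2/(R)-BINAP catalysis (K3PO4, dioxane/H2O) should give (R)-4-Ar-tetrahydro-2H-pyran-2-one F1 (the R centre is expected from this ligand antipode by analogy with cyclic enones). Reduction with iBu2AlH (CH2Cl2, −78 °C) would give the lactol F2, Wittig methylenation (Ph3P=CH2, THF) would open it to (S)-3-Ar-hex-5-en-1-ol F3, and oxidation (2,2,6,6-tetramethylpiperidin-1-oxyl, PhI(OAc)2, MeCN/H2O) would give (S)-3-Ar-hex-5-enoic acid F4. Corey–Bakshi–Shibata reduction of commercial (E)-4-(3,4-dimethoxyphenyl)but-3-en-2-one with (R)-1-methyl-3,3-diphenyltetrahydro-1H,3H-pyrrolo[1,2-c][1,3,2]oxazaborole and BH3·SMe2 should give (S,E)-4-(3,4-dimethoxyphenyl)but-3-en-2-ol F5, and Steglich esterification (DCC, 4-(dimethylamino)pyridine) of F4 with F5 the allylic ester F6. Ireland–Claisen rearrangement (LiN(iPr)2, TMSCl, THF, −78 °C → rt; aqueous work-up) would pass through the E silyl ketene acetal F7 and the trimethylsilyl ester F8 to the acyclic acid F9. The chair with the carbinol methyl group equatorial transfers the S carbinol configuration to C6 (R), and the E ketene acetal places C1 as R, so that C1, C2 and C6 already have the configuration of 15. Ring-closing metathesis with RuCl2(H2IMes)(PCy3)(=CHPh) (second-generation Grubbs catalyst, CH2Cl2, 40 °C) and loss of propene would close C4=C5 to the trans,trans acid F10, and MeLi under the conditions of step 7 would give 15; any C1 epimer carried along would be converged by the conditions of step 8.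

2. Step 5. Facial control in the aryl transfer may be lost, protodeboronation may outrun transmetalation, or the aqueous base may open the lactone. The fallback replaces boron-to-rhodium aryl transfer by an anhydrous copper-catalysed conjugate addition, which is known to occur anti to the substituent at position 6 of 5,6-dihydropyran-2-ones; it sets out from 6 and returns at 9. Commercial 4-bromo-2-methoxyphenol would be silylated (TIPSCl, imidazole) to (4-bromo-2-methoxyphenoxy)triisopropylsilane F11 and converted with Mg (THF) into the arylmagnesium bromide F12. Addition of F12 to 6 with CuBr·SMe2 (10 mol%) and TMSCl in THF at −78 °C would give the trimethylsilyl ketene acetal F13, which aqueous NH4Cl hydrolyses to 9. The low temperature and the silyl chloride are chosen so that 1,4-addition outruns substitution at the allylic lactone C–O bond.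

3. Step 8. Equilibration at C1 may stall or stay incomplete, because base is diverted into aldol self-condensation of the methyl ketone or cleavage of the aryl silyl ether, or because a sizeable share of the axial isomer remains at equilibrium (it would then be separated and resubmitted). The fallback corrects C1 at the ester oxidation level, where forcing equilibration cannot cause self-condensation, and reaches the ketone through a Weinreb amide; it sets out from 13 and returns at 15, bypassing steps 7 and 8. Me3SiCHN2 (MeOH/PhMe) would give the all-cis methyl ester F14. NaOMe in MeOH at reflux should equilibrate it to the trans,trans methyl ester F15 (the phenol would be re-silylated with TIPSCl if the ether is lost). MeNHOMe·HCl with iPrMgCl (THF, −20 °C) would give the trans,trans Weinreb amide F16, and MeMgBr (THF, 0 °C) the ketone 15.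

**Further compounds**

F1 | step 6 | (R)-4-[3-methoxy-4-(triisopropylsilyloxy)phenyl]tetrahydro-2H-pyran-2-one | O=C1C[C@H](c2ccc(O[Si](C(C)C)(C(C)C)C(C)C)c(OC)c2)CCO1
F2 | step 6 | (4R)-4-[3-methoxy-4-(triisopropylsilyloxy)phenyl]tetrahydro-2H-pyran-2-ol (both anomers) | OC1C[C@H](c2ccc(O[Si](C(C)C)(C(C)C)C(C)C)c(OC)c2)CCO1
F3 | step 6 | (S)-3-[3-methoxy-4-(triisopropylsilyloxy)phenyl]hex-5-en-1-ol | C=CC[C@H](c1ccc(O[Si](C(C)C)(C(C)C)C(C)C)c(OC)c1)CCO
F4 | step 6 | (S)-3-[3-methoxy-4-(triisopropylsilyloxy)phenyl]hex-5-enoic acid | C=CC[C@H](c1ccc(O[Si](C(C)C)(C(C)C)C(C)C)c(OC)c1)CC(=O)O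
F5 | step 6 | (S,E)-4-(3,4-dimethoxyphenyl)but-3-en-2-ol | C[C@H](O)/C=C/c1ccc(OC)c(OC)c1
F6 | step 6 | (S,E)-4-(3,4-dimethoxyphenyl)but-3-en-2-yl (S)-3-[3-methoxy-4-(triisopropylsilyloxy)phenyl]hex-5-enoate | C=CC[C@H](c1ccc(O[Si](C(C)C)(C(C)C)C(C)C)c(OC)c1)CC(=O)O[C@@H](C)/C=C/c1ccc(OC)c(OC)c1
F7 | step 6 | E trimethylsilyl ketene acetal of F6 | C=CC[C@H](c1ccc(O[Si](C(C)C)(C(C)C)C(C)C)c(OC)c1)/C=C(/O[Si](C)(C)C)O[C@@H](C)/C=C/c1ccc(OC)c(OC)c1
F8 | step 6 | trimethylsilyl ester of F9 | C[Si](C)(C)OC(=O)[C@H]([C@@H](c1ccc(O[Si](C(C)C)(C(C)C)C(C)C)c(OC)c1)CC=C)[C@H](c1ccc(OC)c(OC)c1)/C=C/C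
F9 | step 6 | (2R,3S)-2-[(1R,2E)-1-(3,4-dimethoxyphenyl)but-2-en-1-yl]-3-[3-methoxy-4-(triisopropylsilyloxy)phenyl]hex-5-enoic acid | OC(=O)[C@H]([C@@H](c1ccc(O[Si](C(C)C)(C(C)C)C(C)C)c(OC)c1)CC=C)[C@H](c1ccc(OC)c(OC)c1)/C=C/C
F10 | step 6 | (1R,2S,6R)-6-(3,4-dimethoxyphenyl)-2-[3-methoxy-4-(triisopropylsilyloxy)phenyl]cyclohex-4-ene-1-carboxylic acid | OC(=O)[C@@H]1[C@@H](c2ccc(O[Si](C(C)C)(C(C)C)C(C)C)c(OC)c2)CC=C[C@H]1c1ccc(OC)c(OC)c1
F11 | step 5 | (4-bromo-2-methoxyphenoxy)triisopropylsilane | COc1cc(Br)ccc1O[Si](C(C)C)(C(C)C)C(C)C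
F12 | step 5 | [3-methoxy-4-(triisopropylsilyloxy)phenyl]magnesium bromide | COc1cc([Mg]Br)ccc1O[Si](C(C)C)(C(C)C)C(C)C
F13 | step 5 | trimethylsilyl ketene acetal of 9 | C[Si](C)(C)OC1=C[C@@H](c2ccc(O[Si](C(C)C)(C(C)C)C(C)C)c(OC)c2)C[C@H](/C=C/c2ccc(OC)c(OC)c2)O1
F14 | step 8 | methyl (1S,2S,6R)-6-(3,4-dimethoxyphenyl)-2-[3-methoxy-4-(triisopropylsilyloxy)phenyl]cyclohex-4-ene-1-carboxylate | COC(=O)[C@H]1[C@@H](c2ccc(O[Si](C(C)C)(C(C)C)C(C)C)c(OC)c2)CC=C[C@H]1c1ccc(OC)c(OC)c1
F15 | step 8 | methyl (1R,2S,6R)-6-(3,4-dimethoxyphenyl)-2-[3-methoxy-4-(triisopropylsilyloxy)phenyl]cyclohex-4-ene-1-carboxylate | COC(=O)[C@@H]1[C@@H](c2ccc(O[Si](C(C)C)(C(C)C)C(C)C)c(OC)c2)CC=C[C@H]1c1ccc(OC)c(OC)c1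
F16 | step 8 | (1R,2S,6R)-6-(3,4-dimethoxyphenyl)-N-methoxy-2-[3-methoxy-4-(triisopropylsilyloxy)phenyl]-N-methylcyclohex-4-ene-1-carboxamide | CON(C)C(=O)[C@@H]1[C@@H](c2ccc(O[Si](C(C)C)(C(C)C)C(C)C)c(OC)c2)CC=C[C@H]1c1ccc(OC)c(OC)c1
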